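**Retrosynthetic overview**
1. Last step: the hydroquinone is released from its bis-TBS ether 12; the benzene and furan rings are both bought intact, so no ring is formed in the route.
2. Key disconnection: the bond from furan C4 to the acyloxy-bearing carbon, made by an enantioconvergent, nickel-catalysed electroreductive cross-electrophile coupling of 4-bromofuran 7 with racemic 1-chloroalkyl isovalerate 11. Both carbons are electrophiles, and the step forms the C–C bond, sets the (R) centre and delivers the isovalerate in one operation.
3. Enabling feature: the stereogenic carbon carries the isovalerate oxygen, so it is an O-acylated aldehyde carbon. Its chloride is a weak, acetal-like C–Cl bond, the derived radical is planar and stabilised by the ester oxygen, and the ester C=O can chelate nickel. On the furan, C4 is the β-carbon whose C–Br bond survives a C2-selective coupling.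
4. Fragment 11 is the adduct of 4-methylpent-3-enal (9) and isovaleryl chloride (10); fragment 7 comes from 2,4-dibromofuran (6) and boronate 5 (from bromohydroquinone 1) by a C2-selective Suzuki coupling.

Key step: step 6

Assumptions: the (S,S)-ligand in step 6 is taken to give the (R)-ester; the step is catalyst-controlled, so the (R,R)-ligand is used if a model coupling shows the opposite sense. 2,4-Dibromofuran (6) is taken as a purchasable building block; the fallback for step 3 starts from 3-bromofuran instead.

**Step 1**
Reactants: 1 2-bromobenzene-1,4-diol; 2 tert-butyldimethylsilyl chloride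
Product: 3 2-bromo-1,4-bis(tert-butyldimethylsilyloxy)benzene
Conditions: TBSCl (2.4 equiv), imidazole (5 equiv), DMF, rt
Reagents that add atoms: tert-butyldimethylsilyl chloride (2), CC(C)(C)[Si](C)(C)Cl
Why: Imidazole-mediated silylation of phenols should cap both hydroxyl groups and leave the aryl bromide untouched.

**Step 2**
Reactants: 3 2-bromo-1,4-bis(tert-butyldimethylsilyloxy)benzene; 4 bis(pinacolato)diboron
Product: 5 2-[2,5-bis(tert-butyldimethylsilyloxy)phenyl]-4,4,5,5-tetramethyl-1,3,2-dioxaborolane
Conditions: B2pin2, Pd(dppf)Cl2 (5 mol %), KOAc, 1,4-dioxane, 90 °C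
Reagents that add atoms: bis(pinacolato)diboron (4), CC1(C)OB(OC1(C)C)B1OC(C)(C)C(C)(C)O1
Why: Miyaura borylation of the aryl bromide under the weak base KOAc should leave the aryl silyl ethers intact and avoids an ortho-silyloxy aryllithium that could undergo silyl migration.

**Step 3**
Reactants: 5 2-[2,5-bis(tert-butyldimethylsilyloxy)phenyl]-4,4,5,5-tetramethyl-1,3,2-dioxaborolane; 6 2,4-dibromofuran
Product: 7 4-bromo-2-[2,5-bis(tert-butyldimethylsilyloxy)phenyl]furan
Conditions: Pd(PPh3)4 (5 mol %), K3PO4, DME/H2O, 65 °C, slight excess of 6
Reagents that add atoms: none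
Why: In this site-selective Suzuki–Miyaura coupling, oxidative addition should prefer the α C2–Br bond next to the ring oxygen over the β C4–Br bond, so mono-arylation leaves the C4 bromide for step 6.

**Step 4**
Reactants: 8 4-methylpent-3-en-1-ol
Product: 9 4-methylpent-3-enal
Conditions: Dess–Martin periodinane, CH2Cl2, 0 °C to rt; cold NaHCO3/Na2S2O3 wash; used at once as a dried CH2Cl2 solution
Reagents that add atoms: none
Why: Dess–Martin oxidation is non-basic and stops at the aldehyde, so the β,γ-olefin should not move into conjugation if the volatile product is used immediately.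

**Step 5**
Reactants: 9 4-methylpent-3-enal; 10 3-methylbutanoyl chloride (isovaleryl chloride)
Product: 11 racemic 1-chloro-4-methylpent-3-en-1-yl 3-methylbutanoate
Conditions: ZnCl2 (2 mol %), CH2Cl2, −20 to 0 °C; pentane dilution, filtration through Celite, cold concentration; used crude
Reagents that add atoms: 3-methylbutanoyl chloride (10), CC(C)CC(Cl)=O
Why: Lewis-acid-catalysed addition of an acyl chloride across the aldehyde C=O (1-chloroalkyl ester formation) is a known, atom-economic reaction of enolisable aliphatic aldehydes, run cold and briefly to spare the olefin; the new centre is deliberately racemic because step 6 is enantioconvergent.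

**Step 6**
Reactants: 7 4-bromo-2-[2,5-bis(tert-butyldimethylsilyloxy)phenyl]furan; 11 racemic 1-chloro-4-methylpent-3-en-1-yl 3-methylbutanoate
Product: 12 (1R)-1-{5-[2,5-bis(tert-butyldimethylsilyloxy)phenyl]furan-3-yl}-4-methylpent-3-en-1-yl 3-methylbutanoate
Conditions: NiBr2·dme (10 mol %), (S,S)-4-heptyl-BiOX [(4S,4′S)-4,4′-di(heptan-4-yl)-4,4′,5,5′-tetrahydro-2,2′-bioxazole] (12 mol %), NaI (20 mol %), nBu4NPF6, DMA/THF, undivided cell, Zn anode / Ni-foam cathode, constant current (ca. 2.2 F/mol), 0 °C; 11 (1.5 equiv)
Reagents that add atoms: none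
Why: Proposed new method: the chiral bis(oxazoline)–nickel catalyst, turned over at the cathode with zinc dissolving at the anode, is expected to add oxidatively to the C4–Br bond of 7, abstract chlorine from either enantiomer of 11 to give the planar, oxygen-stabilised α-acyloxyalkyl radical, capture it as a Ni(III)(furyl)(alkyl) species and reductively eliminate the furan C4–C(sp3) bond. The closest known reaction types are the Ni/bis(oxazoline)-catalysed enantioconvergent couplings of racemic 1-haloalkyl esters with alkyl nucleophiles and the asymmetric nickel-catalysed reductive and electroreductive cross-electrophile couplings of (hetero)aryl halides with secondary benzylic chlorides; new here is the union of an α-acyloxyalkyl chloride with a β-furyl bromide under enantiocontrol at constant current. No ring is closed. The single stereocentre is set under catalyst control, since the ligand, helped by chelation of the ester carbonyl to nickel, differentiates the two faces of the radical at capture and reductive elimination, so both antipodes of 11 converge on the (R)-ester. The step needs cross- over homo-coupling, which is secured by the different activation modes of the two electrophiles (two-electron oxidative addition at the sp2 C–Br bond, halogen abstraction at the weak sp3 C–Cl bond) and by dosing the electrons through the current. The trisubstituted olefin and the aryl silyl ethers should be inert at the cell potential, and the 3-exo cyclisation of the homoallylic radical is reversible and unproductive.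

**Step 7**
Reactants: 12 (1R)-1-{5-[2,5-bis(tert-butyldimethylsilyloxy)phenyl]furan-3-yl}-4-methylpent-3-en-1-yl 3-methylbutanoate
Product: 13 (1R)-1-[5-(2,5-dihydroxyphenyl)furan-3-yl]-4-methylpent-3-en-1-yl 3-methylbutanoate (CNP0296263.1)
Conditions: TBAF (2.2 equiv), AcOH (2.5 equiv), degassed THF, 0 °C, argon; work-up with degassed solvents
Reagents that add atoms: none
Why: Buffered fluoride cleavage of the two aryl silyl ethers should be fast at 0 °C, while the acetic acid buffer keeps the secondary isovalerate, the olefin, the furan and the stereocentre untouched and exclusion of air limits oxidation of the hydroquinone.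

**Compound list**
1 | 2-bromobenzene-1,4-diol | Oc1ccc(O)c(Br)c1 | starting material
2 | tert-butyldimethylsilyl chloride | CC(C)(C)[Si](C)(C)Cl | starting material
3 | 2-bromo-1,4-bis(tert-butyldimethylsilyloxy)benzene | CC(C)(C)[Si](C)(C)Oc1ccc(O[Si](C)(C)C(C)(C)C)c(Br)c1 | intermediate
4 | bis(pinacolato)diboron | CC1(C)OB(OC1(C)C)B1OC(C)(C)C(C)(C)O1 | starting material
5 | 2-[2,5-bis(tert-butyldimethylsilyloxy)phenyl]-4,4,5,5-tetramethyl-1,3,2-dioxaborolane | CC(C)(C)[Si](C)(C)Oc1ccc(O[Si](C)(C)C(C)(C)C)c(B2OC(C)(C)C(C)(C)O2)c1 | intermediate
6 | 2,4-dibromofuran | Brc1coc(Br)c1 | starting material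
7 | 4-bromo-2-[2,5-bis(tert-butyldimethylsilyloxy)phenyl]furan | CC(C)(C)[Si](C)(C)Oc1ccc(O[Si](C)(C)C(C)(C)C)c(-c2cc(Br)co2)c1 | intermediate
8 | 4-methylpent-3-en-1-ol | CC(C)=CCCO | starting material
9 | 4-methylpent-3-enal | CC(C)=CCC=O | intermediate
10 | 3-methylbutanoyl chloride | CC(C)CC(Cl)=O | starting material
11 | racemic 1-chloro-4-methylpent-3-en-1-yl 3-methylbutanoate | CC(C)=CCC(Cl)OC(=O)CC(C)C | intermediate
12 | (1R)-1-{5-[2,5-bis(tert-butyldimethylsilyloxy)phenyl]furan-3-yl}-4-methylpent-3-en-1-yl 3-methylbutanoate | CC(C)=CC[C@@H](OC(=O)CC(C)C)c1coc(-c2cc(O[Si](C)(C)C(C)(C)C)ccc2O[Si](C)(C)C(C)(C)C)c1 | intermediate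
13 | (1R)-1-[5-(2,5-dihydroxyphenyl)furan-3-yl]-4-methylpent-3-en-1-yl 3-methylbutanoate | CC(C)=CC[C@@H](OC(=O)CC(C)C)c1coc(-c2cc(O)ccc2O)c1 | target

**Step count**
Total steps: 7. Longest linear sequence: 5 (steps 1, 2, 3, 6, 7).

**Steps most likely to fail**

Step 6 (Proposed new method). What may go wrong: homo-coupling or hydrodehalogenation may outrun cross-coupling, the facial discrimination of the α-acyloxy radical may be poor, or β-hydride elimination may give the enol ester. The fallback uses known chemistry, sets out from 7 and comes back at 12. Bromine–lithium exchange on 7 (n-BuLi, THF, −78 °C) and addition to aldehyde 9 should give the racemic alcohol 1-{5-[2,5-bis(tert-butyldimethylsilyloxy)phenyl]furan-3-yl}-4-methylpent-3-en-1-ol F1. Dess–Martin oxidation should give the ketone 1-{5-[2,5-bis(tert-butyldimethylsilyloxy)phenyl]furan-3-yl}-4-methylpent-3-en-1-one F2. Corey–Bakshi–Shibata reduction with (S)-Me-CBS and catecholborane (toluene, −78 °C, chosen to spare the olefin) should give, with the furyl group as the large substituent, the alcohol (1R)-1-{5-[2,5-bis(tert-butyldimethylsilyloxy)phenyl]furan-3-yl}-4-methylpent-3-en-1-ol F3. Acylation of F3 with 10 (pyridine, DMAP, CH2Cl2, 0 °C) proceeds with retention at carbon and gives 12.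

Step 5. What may go wrong: Lewis-acid-induced migration of the β,γ-olefin into conjugation, addition of HCl to the olefin, or ionisation and elimination of the chloro ester on concentration. The fallback avoids aldehyde 9 and any Lewis acid by generating the same radical decarboxylatively; it sets out from 10 and comes back at 12. Williamson etherification of 2-methylbut-3-en-2-ol with bromoacetic acid (NaH, THF) should give 2-[(2-methylbut-3-en-2-yl)oxy]acetic acid F4. Its dianion (LDA, THF, −78 to 0 °C) should undergo [2,3]-Wittig rearrangement to racemic 2-hydroxy-5-methylhex-4-enoic acid F5. Acylation with 10 (pyridine, CH2Cl2; aqueous work-up hydrolyses any mixed anhydride) should give racemic 5-methyl-2-[(3-methylbutanoyl)oxy]hex-4-enoic acid F6. Coupling with N-hydroxyphthalimide (DIC, DMAP) should give the redox-active ester 1,3-dioxoisoindolin-2-yl 5-methyl-2-[(3-methylbutanoyl)oxy]hex-4-enoate F7. F7 is then joined to 7 under the nickel/ligand conditions of step 6; nickel-catalysed reductive decarboxylative arylation of N-acyloxyphthalimides is a known reaction type, and this returns to 12.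

Step 3. What may go wrong: loss of site selectivity (double arylation), protodeboronation of the hindered ortho-silyloxy boronate, base-induced loss of the aryl silyl ethers, or decomposition of the labile dibromofuran. The fallback reverses the roles of the coupling partners; it sets out from 3 and comes back at 7. Bromine–lithium exchange on 3 (n-BuLi, THF, −78 °C) with an immediate iodine quench should give 2-iodo-1,4-bis(tert-butyldimethylsilyloxy)benzene F8. Iridium-catalysed C–H borylation of 3-bromofuran with 4 ([Ir(OMe)(cod)]2, dtbpy, hexane, rt), directed by sterics to C5, should give 2-(4-bromofuran-2-yl)-4,4,5,5-tetramethyl-1,3,2-dioxaborolane F9. Suzuki–Miyaura coupling of F9 with F8 (Pd(PPh3)4, K3PO4, THF/H2O, 50 °C), in which the aryl iodide should react well ahead of either furyl C–Br bond, gives 7.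

**Further compounds**
F1 | step 6 | racemic 1-{5-[2,5-bis(tert-butyldimethylsilyloxy)phenyl]furan-3-yl}-4-methylpent-3-en-1-ol | CC(C)=CCC(O)c1coc(-c2cc(O[Si](C)(C)C(C)(C)C)ccc2O[Si](C)(C)C(C)(C)C)c1
F2 | step 6 | 1-{5-[2,5-bis(tert-butyldimethylsilyloxy)phenyl]furan-3-yl}-4-methylpent-3-en-1-one | CC(C)=CCC(=O)c1coc(-c2cc(O[Si](C)(C)C(C)(C)C)ccc2O[Si](C)(C)C(C)(C)C)c1
F3 | step 6 | (1R)-1-{5-[2,5-bis(tert-butyldimethylsilyloxy)phenyl]furan-3-yl}-4-methylpent-3-en-1-ol | CC(C)=CC[C@@H](O)c1coc(-c2cc(O[Si](C)(C)C(C)(C)C)ccc2O[Si](C)(C)C(C)(C)C)c1
F4 | step 5 | 2-[(2-methylbut-3-en-2-yl)oxy]acetic acid | C=CC(C)(C)OCC(=O)O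
F5 | step 5 | racemic 2-hydroxy-5-methylhex-4-enoic acid | CC(C)=CCC(O)C(=O)O
F6 | step 5 | racemic 5-methyl-2-[(3-methylbutanoyl)oxy]hex-4-enoic acid | CC(C)=CCC(OC(=O)CC(C)C)C(=O)O
F7 | step 5 | racemic 1,3-dioxoisoindolin-2-yl 5-methyl-2-[(3-methylbutanoyl)oxy]hex-4-enoate | CC(C)=CCC(OC(=O)CC(C)C)C(=O)ON1C(=O)c2ccccc2C1=O
F8 | step 3 | 2-iodo-1,4-bis(tert-butyldimethylsilyloxy)benzene | CC(C)(C)[Si](C)(C)Oc1ccc(O[Si](C)(C)C(C)(C)C)c(I)c1
F9 | step 3 | 2-(4-bromofuran-2-yl)-4,4,5,5-tetramethyl-1,3,2-dioxaborolane | CC1(C)OB(c2cc(Br)co2)OC1(C)C
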